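A neighbour with less protic impurity is simulated beside this flask, so the reckoning made here must also serve there.

first end groups 0.10 M (fed, over 4.0 h); second end groups 1.00 equiv; protic impurity 0.100 M; time 8.0 d

    second end groups + protic impurity → quenched reagent (k1 = 4.3 × 10⁻⁴ /M/s)
    first end groups + second end groups → links (k2 = 0.0026 /M/s)

- the reaction counts as stopped when no species that holds the first end groups changes by six tenths of a point or more over the second half of the time
- run time (flask): 8.0 d

- which holds at 8.0 d: what has brought the reaction to rest, or that it has not come to rest (all of the first end groups has reacted / it is still moving / the second end groups has run out first)
- amount of links at 8.0 d, in percent of the first end groups charged

Two of us dispute how the second end groups are split between the two steps that consume them. My colleague compares the constants: their ratio, the selectivity factor, is 6.05, so with c(first end groups) and c(protic impurity) as charged, links take 85.8% of what is consumed.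

I object that the first end groups arrive over 4.0 h, and their half-life by step 2 at the charged concentrations is 0.74 h, shorter. So I take links to form at about the dosing rate, 0.0250 M/h, while quenching at the charged concentrations runs at 0.0155 M/h. The feed share, the dosing rate divided by the sum of these two rates, is 61.8%. With the second end groups charged at 1.00 equiv, this is also my rough estimate of the links.

The forecast stands on my side of the dispute, though not on my number. It gives 65.5%, within 63.5% to 67.5%, and says the second end groups has run out first, on the ground that "the impurity takes a real share". My figure is lower.

The simulation gives 65.3% and the second end groups has run out first: at 8.00 d, 0% of the second end groups is left and 34.7% of the first end groups stands unreacted. The forecast holds, and my colleague's view loses here. That view takes c(first end groups) at its full charge, whereas this flask held 51.8% of it at 0.167 d, the end of the feed.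

The shortfall is due to quenching: the conversion of first end groups is 65.3% in this flask and 99.4% in the same run with that step struck out. The feed share of 61.8% lies 3.5 percentage points below the result, and it is a rough figure, since 51.8% of the first end groups still stood at 0.167 d. In the neighbour with 0.060 M of protic impurity, the feed share becomes 72.9%, and that flask gives 76.1%.

All constants are those of an exercise.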